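At 20 h you read the next flask, and first you choose its charge: 0.10 M of solid substrate, or Wednesday's 0.15 M again.

- Wednesday's: solid substrate 0.15 M; gas 31 mM (held); run made earlier
- flask: solid substrate 0.10 M; gas 31 mM (held); time 20 h

- Wednesday's (time / h: target / %, dissolved substrate / %): 1.00: 0.8, 1.2; 2.00: 2.6, 0.5; 3.00: 5.6, 1.3; 4.00: 6.1, 0.5

(readings scatter by 0.5 percentage points)

1. target at 20 h, in percent of the solid substrate charged
2. concentration of dissolved substrate in solution at 20 h, in percent of saturation

- given per volume of solution although it is solid: solid substrate
- at the start none of coupling partner is dissolved
- steps under discussion: solid substrate <-> dissolved substrate; dissolved substrate + coupling partner -> target; target <-> isomer of the product; gas <-> coupling partner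
- at the start none of the solid substrate is in solution
- dissolved substrate means what is dissolved; the solid is not counted in it

The concentration to watch is c(dissolved substrate). In Wednesday's run it averages 1.31 mM and stays flat within the scatter, while target climbs from 0.8 % to 6.1 %. So take the rate as zero-order in the solid charged for as long as solid stands. That rise gives 2.65 mM/h; call this the pace, the concentration of target formed per hour.

Your estimate: over 20 h the pace comes to 53.0 mM, whichever of the two charges you pick, and that sum covers target and its isomer together. It is 35.3 % of 0.15 M but 53.0 % of 0.10 M, and on this reckoning solid still stands at the reading, because the sum is less than the charge. So charge 0.10 M and keep the time. You can't tell from these readings whether the flat level is saturation, so you leave that answer open.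

The forecast, whose figures differ from your sum, gives 45 % of target and 92 % of saturation, reading the level as “a solid-buffered, near-saturated solution”.

The flask gives 48.1 % of target, with dissolved substrate at 1.03 % of saturation.

    solid substrate ⇌ dissolved substrate, rate k1*(cs1 - [dissolved substrate]) while solid is left; crystals form when [dissolved substrate] > cs1 (solubility = 0.0780 M, k = 0.0384 /h)
    dissolved substrate + coupling partner → target (k = 163 /M/h)
    target ⇌ isomer of the product (K = 0.910, k = 0.0245 /h)
    gas ⇌ coupling partner, rate k4*(csat - [coupling partner]) (kL = 0.352 /h)

In this flask target and isomer together make 58.3 % of the charge at 20.0 h, against your 53.0 %. At 7.03 h this flask makes target 7.24 times faster than it uses it up, each step taken net, and by 20.0 h its isomer stands at 10.3 %. In the neighbour flask with 0.17 M, the pace gives 31.2 % of its charge for the two together, and at 20.0 h that flask holds 28.3 % of target and 6.05 % of isomer, each in percent of its own charge.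

The earlier runs and the new flask were generated by integration for substances that don't exist; noise was put on by code.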